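A small charge of solid substrate reaches target by dissolving and then coupling with the partner, so I follow one dissolved molecule and ask whether it couples in time.

| setting | Thursday's | Sunday's | flask |
|---|---|---|---|
| solid substrate | 0.12 M | 0.12 M | 0.12 M |
| coupling partner | 0.12 M | 0.18 M | 0.240 M |
| remark | run made earlier | run made earlier |  |
| time |  |  | 15 min |

| run | time / min | target / % | solid substrate / % |
|---|---|---|---|
| Thursday's | 1.50 | 4.5 | 82.9 |
| Thursday's | 3.00 | 9.9 | 70.1 |
| Thursday's | 5.00 | 23.8 | 56.4 |
| Thursday's | 6.00 | 27.3 | 45.2 |
| Thursday's | 8.00 | 39.8 | 32.5 |
| Thursday's | 10.0 | 50.8 | 18.3 |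
| Thursday's | 12.0 | 60.2 | 6.0 |
| Sunday's | 1.00 | 0.9 | 89.2 |
| Sunday's | 1.33 | 2.1 | 86.4 |
| Sunday's | 2.00 | 6.9 | 78.0 |
| Sunday's | 3.00 | 13.7 | 70.1 |
| Sunday's | 5.00 | 29.4 | 50.7 |
| Sunday's | 8.00 | 50.3 | 27.1 |
| Sunday's | 12.0 | 76.0 | 0 |

(scatter of a reading: 1 percentage point)
- as a solid, counted per litre of solution: solid substrate
- the earlier runs were read with a standard deviation of 1 percentage point
- at the start none of the solid substrate is in solution
1. how much target there is at 15 min, in percent of the solid substrate charged
2. the change that raises the amount of target at 15 min, in percent of the solid substrate charged most ("none" if none brings more than 2 percentage points) (alpha / eta / delta / none)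
3. amount of target at 15 min, in percent of the solid substrate charged, after alpha
- alpha: doubling the solubility of the solid substrate, all else as stated
- eta: doubling the dissolution coefficient of the solid substrate, all else as stated
- delta: doubling the amount of coupling partner, all else as stated

As a first reckoning I take what is neither solid nor target as dissolved substrate. In Sunday's run it stood at 19.9 % at 5.00 min, while target rose by 37 percentage points between 3.00 min and 8.00 min. So with about 0.145 M of partner, a dissolved molecule couples at a pseudo-first-order 0.368 min⁻¹. Scaled to the partner left over once the charged substrate has reacted, this gives the coupling wait, the half-life of a dissolved molecule late in the asked flask: 2.27 min.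

Two chemists dispute the asked flask. The second calls dissolving the rate-limiting step: at Sunday's pace the solid clears by about 11.0 min, and the wait is shorter, so target should reach nearly 100 %, and faster dissolving should help most.

The first counts the tail: the 4.03 min after clearing is less than two waits, so 29.3 % of what is then dissolved survives. Taking Sunday's 22.6 % at 8.00 min as that amount, my own reckoning leaves 6.62 % and gives 93.4 % target. The forecast, on this side, says 95 %, 98.7 % after alpha, and delta as best: “The remaining 4 min of coupling leaves about 5 % unreacted”.

The flask gives 93.2 %, and 95.7 % after alpha; delta is best, gaining 5.3 points against 2.5 points for alpha and 2.3 points for eta.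

    dissolved substrate + target → side product (k = 0.00230 L mol⁻¹ s⁻¹)
    dissolved substrate + coupling partner → target (k = 0.0460 L mol⁻¹ s⁻¹)
    solid substrate ⇌ dissolved substrate, rate k3*(cs3 - [dissolved substrate]) while solid is left; crystals form when [dissolved substrate] > cs3 (solubility = 0.0770 M, k = 0.00320 s⁻¹)

Dissolving and coupling ran together while solid stood, 26.6 % of it at 7.50 min beside 17.2 % dissolved. By 15 min the solid was at 0 % and coupling ran on, but the 6.80 % short of full target was not all waiting: 3.48 % was still dissolved and 3.34 % stood as side product, formed from dissolved substrate and target, each of it counting as two. The answer has moved 5 points at 0.142 M of solid. The second view holds with 0.048 M of solid: clearing near 4.39 min and a wait of 1.42 min leave 7.47 waits, and that flask holds 98.8 % target.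

(The earlier runs and the new flask are simulated with made-up constants; scatter was added.)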